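At late times this flask can be counted: each target formed has taken one reagent, and each turn of the chain has freed one released group.

| setting | elm | flask |
|---|---|---|
| solid substrate | 1.3 M | 1.3 M |
| reagent | 1.56 M | 1.56 M |
| initiator | 23 mM | 23 mM |
| remark | the very flask that is asked about, followed so far |  |
| time |  | 40 min |

- elm (time / min: solid substrate / %, target / %): 1.50: 65.9, 8.4; 2.50: 51.5, 17.5; 4.00: 36.6, 32.2; 6.00: 17.5, 51.0; 8.00: 0.2, 67.7; 12.0: 0.2, 87.2; 20.0: 0, 96.3

(scatter of a reading: 0.5 percentage points)

- amounts and yields of target count idle adduct B too
- amounts and yields of released group count idle adduct A too
- given per volume of solution although it is solid: solid substrate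
- the numbers in the tables scatter by 0.5 percentage points (one standard deviation)
- steps that have been proposed: initiator -> 2 initiating radical; starting material + initiating radical -> capped initiator + first chain carrier; reagent + first chain carrier -> target + second chain carrier; starting material + second chain carrier -> released group + first chain carrier; 2 second chain carrier -> ended chains; reagent + released group <-> idle adduct A; solid substrate <-> starting material; reagent + target <-> idle adduct B
- at the start none of the solid substrate is in solution
- what has only dissolved of solid substrate counts as not reacted
- the earlier runs do not show how much of reagent is bound; that part of a forecast is a guess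

- part of the solid substrate that has reacted (what has only dissolved counts as not reacted) at 40 min
- share of free reagent in free reagent and idle adduct A together, at 40 min

Reagent charged over solid substrate charged is 1.20 in this flask; this is the reagent cover, which caps target as a fraction of the charge when it stands under one. Here it stands above one, so solid substrate is the limiting reagent, and 0.200 of the charge remains as reagent, free or bound, once the solid substrate has reacted.

The readings supply the other end: the share not yet target fell from 12.8% at 12.0 min to 3.70% at 20.0 min. The same fall carried on to 40 min leaves 0.166%, so this reckoning puts c at 99.8%. The cover gives the reagent pool but not its split, which the readings do not show.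

The forecast gave 99.1%, lower than this reckoning, and 35%, with the words “so this is a guess”. The flask gives 99.8%, close to the reckoned c, and 0.831%.

    initiator → 2 initiating radical (k = 0.00140 s⁻¹)
    starting material + initiating radical → capped initiator + first chain carrier (k = 30000 M⁻¹ s⁻¹)
    reagent + first chain carrier → target + second chain carrier (k = 330 M⁻¹ s⁻¹)
    starting material + second chain carrier → released group + first chain carrier (k = 5900 M⁻¹ s⁻¹)
    2 second chain carrier → ended chains (k = 3.40 × 10⁷ M⁻¹ s⁻¹)
    reagent + released group ⇌ idle adduct A, settled at all times (K = 120 M⁻¹)
    solid substrate ⇌ starting material, rate k7*(cs7 - [starting material]) while solid is left; crystals form when [starting material] > cs7 (solubility = 0.570 M, k = 0.0140 s⁻¹)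
    reagent + target ⇌ idle adduct B, settled at all times (K = 0.250 M⁻¹)

In this flask at 40.0 min, idle adduct A holds 0.199 of the charge, nearly all of the spare 0.200, and the association constant 120 M⁻¹ times the 0.994 M of released group outside the adduct gives 119 bound reagent per free one. A neighbour flask charged with 0.39 M of reagent has a cover of 0.300 and holds target at 30.0% of the solid substrate charged at 40.0 min.

The earlier runs and the new flask were generated by integration from invented constants, noise included.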